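**Retrosynthetic overview**
- Cacospongin D ⇐ its 4-bromo analogue (CO2H installed last by Br/Li exchange and CO2) ⇐ sp2–sp3 Suzuki union at side-chain C5–C6 between an (E)-vinyl iodide (ring half) and the 9-BBN adduct of an (E)-dienyl bromophenol (arene half).
- Arene half ⇐ ortho C-alkylation of 4-bromophenol with the bromide of (E)-3-methylpent-2-en-4-yn-1-ol; the 2E olefin is bought and never touched.
- Ring half ⇐ Zr-catalysed syn-methylalumination/iodination of a terminal alkyne (sets 6E) ⇐ dihydro-β-ionone.
- Key disconnection: the ring C1–C6 bond (ring carbon bearing the side chain to the gem-dimethyl carbon), formed by radical (metal-hydride HAT) cyclisation of a tertiary radical onto the central carbon of an acyclic β-allenyl ketone ⇐ propargyl Claisen of dehydrolinalool ⇐ homoprenyl Grignard + butynone.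
- Ring order: the cyclohexene is the only ring formed (step 3); the benzene ring is purchased.

Assumption: the target has no stereocentres, so "single enantiomer" reduces to controlling both E-olefins and the position of the ring olefin. All starting materials (1, 2, 4, 9, 11) are taken as commercially available.

**Step 1**
Reactants: 1 (5-bromo-2-methylpent-2-ene), 2 (but-3-yn-2-one)
Product: 3 (3,7-dimethyloct-6-en-1-yn-3-ol, dehydrolinalool, racemic)
Conditions: 1, Mg, THF; CeCl3, −78 °C; then 2, −78 → 0 °C
Reagents that add atoms: none
Why: Grignard/organocerium (Imamoto) 1,2-addition to the ketone outruns deprotonation of the alkyne C–H and conjugate addition; the new carbinol centre is racemic and is destroyed in step 2.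

**Step 2**
Reactants: 3, 4 (2-methoxypropene)
Product: 5 (6,10-dimethylundeca-4,5,9-trien-2-one, racemic allene)
Conditions: 4 (3 equiv), cat. p-TsOH, hydroquinone, sealed tube, 90 °C
Reagents that add atoms: none beyond reactant 4
Why: Saucy–Marbet reaction, i.e. acid-catalysed formation of the propargyl isopropenyl ether followed by propargyl Claisen [3,3] rearrangement to the β-allenyl ketone (the industrial pseudoionone precursor); base is avoided so the allene does not isomerise to the dienone.

**Step 3 (key step)**
Reactants: 5
Product: 6 (4-(2,6,6-trimethylcyclohex-1-en-1-yl)butan-2-one, dihydro-β-ionone)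
Conditions: Mn(dpm)3 (10 mol %), PhSiH3, t-BuOOH, i-PrOH, 0.01 M, rt
Reagents that add atoms: none (PhSiH3 supplies only H)
Why: Proposed new method: Markovnikov HAT from Mn–H to the trisubstituted alkene gives the tertiary radical, which closes the six-membered ring by attack on the central allene carbon (5-exo attack on the methyl-bearing allene terminus would create vicinal quaternary centres and a vinyl radical), leaving the ring C=C already in the tetrasubstituted position and an exocyclic allyl radical that is reduced by H-transfer at its less hindered terminus; the closest known chemistry is the MHAT reductive radical cyclisation/HAT hydrogenation of Shenvi and Baran combined with classical radical cyclisations onto the central carbon of allenes.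

**Step 4**
Reactants: 6
Product: 7 (2-(but-3-yn-1-yl)-1,3,3-trimethylcyclohex-1-ene)
Conditions: LDA, THF, −78 °C; ClP(O)(OEt)2; then LDA (2.2 equiv), −78 °C → rt
Reagents that add atoms: none
Why: Negishi methyl ketone → terminal alkyne conversion through the kinetic (methyl-side) enol phosphate and elimination, precedented on β-ionone; the tetrasubstituted ring alkene is inert.

**Step 5**
Reactants: 7
Product: 8 (2-[(3E)-4-iodo-3-methylbut-3-en-1-yl]-1,3,3-trimethylcyclohex-1-ene)
Conditions: Me3Al, Cp2ZrCl2 (cat.), CH2Cl2, rt; then I2, THF, −30 → 0 °C
Reagents that add atoms: trimethylaluminium, C[Al](C)C (adds CH3); iodine, II (adds I)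
Why: Negishi Zr-catalysed methylalumination is a syn addition with Al on the terminal carbon, and iodinolysis proceeds with retention, so the 6E trisubstituted olefin is set with >98% E.

**Step 6**
Reactants: 9 ((2E)-3-methylpent-2-en-4-yn-1-ol)
Product: 10 ((3E)-5-bromo-3-methylpent-3-en-1-yne)
Conditions: PBr3, cat. pyridine, Et2O, −10 °C; used crude
Reagents that add atoms: phosphorus tribromide, BrP(Br)Br (adds Br)
Why: SN2 bromination of the primary allylic alcohol; the conjugated primary bromide is the favoured regioisomer and the E olefin is untouched.

**Step 7**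
Reactants: 11 (4-bromophenol), 10
Product: 12 (4-bromo-2-[(2E)-3-methylpent-2-en-4-yn-1-yl]phenol)
Conditions: NaH (1 equiv), toluene, 0 °C; then 10, rt
Reagents that add atoms: none
Why: The tight sodium phenoxide ion pair in a non-polar solvent undergoes ortho C-allylation (classical phenol prenylation conditions) by SN2 at the primary carbon, with the para position blocked by Br and the E geometry retained.

**Step 8**
Reactants: 12
Product: 13 (4-bromo-2-[(2E)-3-methylpenta-2,4-dien-1-yl]phenol)
Conditions: H2 (1 atm), Lindlar catalyst, quinoline, EtOAc, rt, stopped at 1 equiv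
Reagents that add atoms: none (H2 only)
Why: Lindlar semi-hydrogenation of the terminal alkyne to the vinyl group; the poisoned catalyst leaves the aryl bromide and the trisubstituted E olefin alone.

**Step 9**
Reactants: 13, 8
Product: 14 (4-bromo-2-[(2E,6E)-3,7-dimethyl-9-(2,6,6-trimethylcyclohex-1-en-1-yl)nona-2,6-dien-1-yl]phenol)
Conditions: 13, 9-BBN (2.3 equiv), THF, 0 °C → rt; then 8, PdCl2(dppf) (5 mol %), AsPh3, Cs2CO3, DMF/H2O, rt
Reagents that add atoms: none (9-BBN supplies only H)
Why: 9-BBN hydroborates only the terminal vinyl carbon of the 4-substituted 1,3-diene (one equivalent is consumed by the phenol), and the B-alkyl Suzuki–Miyaura coupling with the vinyl iodide proceeds at rt with retention of the 6E geometry, far faster than oxidative addition into the electron-rich aryl bromide.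

**Step 10**
Reactants: 14
Product: 15 (cacospongin D, 4-hydroxy-3-[(2E,6E)-3,7-dimethyl-9-(2,6,6-trimethylcyclohex-1-en-1-yl)nona-2,6-dien-1-yl]benzoic acid)
Conditions: NaH, THF, 0 °C; t-BuLi (2.2 equiv), −78 °C; CO2; cold aq. citric acid
Reagents that add atoms: carbon dioxide, O=C=O (adds CO2)
Why: Br/Li exchange on the pre-formed phenoxide followed by carboxylation of the aryllithium gives the acid para to OH; the isolated olefins are inert and the mild acidic work-up avoids chroman formation.

**Compound list**
1 | 5-bromo-2-methylpent-2-ene | CC(C)=CCCBr | starting material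
2 | but-3-yn-2-one | CC(=O)C#C | starting material
3 | 3,7-dimethyloct-6-en-1-yn-3-ol (racemic) | CC(C)=CCCC(C)(O)C#C | intermediate
4 | 2-methoxypropene | COC(C)=C | starting material
5 | 6,10-dimethylundeca-4,5,9-trien-2-one (racemic allene) | CC(=O)CC=C=C(C)CCC=C(C)C | intermediate
6 | 4-(2,6,6-trimethylcyclohex-1-en-1-yl)butan-2-one | CC(=O)CCC1=C(C)CCCC1(C)C | intermediate
7 | 2-(but-3-yn-1-yl)-1,3,3-trimethylcyclohex-1-ene | C#CCCC1=C(C)CCCC1(C)C | intermediate
8 | 2-[(3E)-4-iodo-3-methylbut-3-en-1-yl]-1,3,3-trimethylcyclohex-1-ene | CC1=C(CC/C(C)=C/I)C(C)(C)CCC1 | intermediate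
9 | (2E)-3-methylpent-2-en-4-yn-1-ol | C#C/C(C)=C/CO | starting material
10 | (3E)-5-bromo-3-methylpent-3-en-1-yne | C#C/C(C)=C/CBr | intermediate
11 | 4-bromophenol | Oc1ccc(Br)cc1 | starting material
12 | 4-bromo-2-[(2E)-3-methylpent-2-en-4-yn-1-yl]phenol | C#C/C(C)=C/Cc1cc(Br)ccc1O | intermediate
13 | 4-bromo-2-[(2E)-3-methylpenta-2,4-dien-1-yl]phenol | C=C/C(C)=C/Cc1cc(Br)ccc1O | intermediate
14 | 4-bromo-2-[(2E,6E)-3,7-dimethyl-9-(2,6,6-trimethylcyclohex-1-en-1-yl)nona-2,6-dien-1-yl]phenol | CC1=C(CC/C(C)=C/CC/C(C)=C/Cc2cc(Br)ccc2O)C(C)(C)CCC1 | intermediate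
15 | cacospongin D | CC1=C(CC/C(C)=C/CC/C(C)=C/Cc2cc(C(=O)O)ccc2O)C(C)(C)CCC1 | target

**Totals**
Total steps: 10. Longest linear sequence: 7 (steps 1 → 2 → 3 → 4 → 5 → 9 → 10); the arene half (steps 6–8) is made in parallel.

**Three steps most likely to fail, with fallbacks**
1. Step 3 (radical cyclisation). Risks are reduction of the tertiary radical before it cyclises and competing HAT to the allene. Fallback: make the closure polarity-matched. Convert 3 to its methyl carbonate and carbonylate (Pd(0), CO, MeOH) to the conjugated 2,3-allenoate. Cyclise under Fe(acac)3/PhSiH3 Giese conditions, where the tertiary radical attacks the electrophilic central carbon, to give methyl (2,6,6-trimethylcyclohexenyl)acetate. Then LiAlH4, I2/PPh3 and lithium acetylide give 7 (about three extra steps).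
2. Step 7 (C- versus O-alkylation of the phenoxide). Fallback: switch to an aryl-metal coupling. Ortho-iodinate 11 (NIS), protect as the MOM ether, perform selective I/Mg exchange (i-PrMgCl·LiCl), run a Cu-catalysed allylic substitution with 10, then remove MOM.
3. Step 10 (late Br/Li exchange on a phenoxide carrying acidic benzylic/allylic CH2). Fallback: replace the organolithium by catalytic carbonylation. Silyl-protect 14, run Pd-catalysed methoxycarbonylation (CO, MeOH) or Ni-catalysed reductive carboxylation with CO2, then deprotect and saponify.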